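**Retrosynthetic overview**
1. Target 6 is cut at the benzylic C–O bond into isomeranzin 3 and senecioic acid 4. One enantioselective oxidative α-acyloxylation (the proposed new step) joins them, sets the (S) centre and installs the ester.
2. Ketone 3 comes from epoxide 2 by a Meinwald 1,2-hydride shift, and 2 comes from osthole 1 by alkene epoxidation.
3. Rings: the coumarin bicycle (benzene ring A, pyranone ring B) is bought intact in 1, so no ring of the target is built. The only ring made is the transient oxirane (step 1), which is opened in step 2.

Assumption: osthole, a catalogue natural product that already carries the full C15 skeleton, is accepted as the commercial starting material; the target stereocentre is (S) as read from the SMILES.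

Catalyst used in step 3: Q*I = (11bS,11'bS)-2,6-bis[3,5-bis(trifluoromethyl)phenyl]-3,3',5,5'-tetrahydro-4,4'-spirobi[dinaphtho[2,1-c:1',2'-e]azepin]-4-ium iodide, a chiral N-spiro quaternary ammonium iodide. The sense of induction of a new reaction cannot be predicted with certainty; if a pilot run shows that the (S,S) salt gives the (R) product, the mirror-image (R,R) salt is used instead.

**Route**

Step 1
Reactants: 1 osthole (7-methoxy-8-(3-methylbut-2-en-1-yl)-2H-chromen-2-one)
Product: 2 (±)-meranzin (8-[(3,3-dimethyloxiran-2-yl)methyl]-7-methoxy-2H-chromen-2-one)
Conditions: mCPBA (1.2 equiv), CH2Cl2, 0 °C → rt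
Reagents that add atoms: mCPBA (3-chloroperoxybenzoic acid), O=C(OO)c1cccc(Cl)c1
Why: Prilezhaev epoxidation; the electron-rich trisubstituted prenyl alkene is oxidised far faster than the electron-poor coumarin C3=C4 bond or the arene, and the oxirane stereocentre (formed racemic) is erased in step 2.

Step 2
Reactants: 2 (±)-meranzin
Product: 3 isomeranzin (7-methoxy-8-(3-methyl-2-oxobutyl)-2H-chromen-2-one)
Conditions: BF3·OEt2 (0.2 equiv), CH2Cl2, −40 → 0 °C
Reagents that add atoms: none
Why: Meinwald rearrangement; BF3 opens the oxirane at its tertiary carbon and a 1,2-hydride shift from the neighbouring CH–O carbon gives the isopropyl ketone, while lactone, aryl methyl ether and coumarin alkene are inert to catalytic BF3 at low temperature and no stereocentre remains.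

Step 3
Reactants: 3 isomeranzin; 4 senecioic acid (3-methylbut-2-enoic acid, 2 equiv)
Product: 6 (S)-1-(7-methoxy-2-oxo-2H-chromen-8-yl)-3-methyl-2-oxobutyl 3-methylbut-2-enoate (target), via α-iodo ketone 5 (not isolated)
Conditions: Q*I (10 mol%), tBuOOH (1.5 equiv, in decane), toluene–MTBE 1:1, 25 °C
Reagents that add atoms: none
Why: Proposed new method: enantioconvergent chiral-ammonium (hypo)iodite-catalysed intermolecular α-acyloxylation of a ketone by a free carboxylic acid; tBuOOH oxidises the iodide of Q*I to the ammonium hypoiodite, which iodinates the benzylic enol of 3 (the only readily enolised α-position that can undergo SN2) to racemic α-iodo ketone 5, 5 racemises quickly by degenerate iodide exchange and reversible enolisation, and the senecioate held as a tight ion pair by the chiral cation in the non-polar medium displaces iodide by SN2 with inversion from (R)-5 faster than from (S)-5 (dynamic kinetic resolution), so the C–O bond, the ester and the (S) centre are made together while iodide returns to the catalyst; the weakly acidic, amine-free medium leaves the hindered α-H of 6, the lactone and both electron-poor alkenes untouched; the closest known reaction types are the racemic tetraalkylammonium iodide/hydroperoxide α-oxyacylation of ketones with carboxylic acids, the enantioselective intramolecular oxidative cyclisations with chiral ammonium hypoiodites, and the enantioconvergent substitution of racemic α-halo ketones by azide under chiral quaternary ammonium ion pairing.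

**Compound list**
1 | osthole: 7-methoxy-8-(3-methylbut-2-en-1-yl)-2H-chromen-2-one | COc1ccc2ccc(=O)oc2c1CC=C(C)C | starting material
2 | (±)-meranzin: 8-[(3,3-dimethyloxiran-2-yl)methyl]-7-methoxy-2H-chromen-2-one, racemic | COc1ccc2ccc(=O)oc2c1CC3OC3(C)C | intermediate
3 | isomeranzin: 7-methoxy-8-(3-methyl-2-oxobutyl)-2H-chromen-2-one | COc1ccc2ccc(=O)oc2c1CC(=O)C(C)C | intermediate
4 | senecioic acid: 3-methylbut-2-enoic acid | CC(C)=CC(=O)O | starting material
5 | α-iodo ketone: 8-(1-iodo-3-methyl-2-oxobutyl)-7-methoxy-2H-chromen-2-one, racemic and interconverting, not isolated | COc1ccc2ccc(=O)oc2c1C(I)C(=O)C(C)C | intermediate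
6 | (S)-1-(7-methoxy-2-oxo-2H-chromen-8-yl)-3-methyl-2-oxobutyl 3-methylbut-2-enoate | COc1ccc2ccc(=O)oc2c1[C@H](OC(=O)C=C(C)C)C(=O)C(C)C | target

**Totals**
Total step count: 3. Longest linear sequence: 3 steps (1 → 2 → 3 → 6); senecioic acid 4 enters in step 3.

**Steps most likely to fail, with fallbacks**

Step 3 (the proposed new step) is the most likely to fail. The ion pair may be too loose for high enantioselectivity, 5 may racemise too slowly, or over-oxidation to the 1,2-diketone or iodination of the arene may compete. The fallback uses known chemistry only; it sets out from 3 and comes back to the route at 6.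
- Ketone 3 is deprotonated at the benzylic position with LiN(SiMe3)2 in THF at −78 °C, and the (Z)-enolate is O-acylated with 3-methylbut-2-enoyl chloride. This gives the (Z)-enol senecioate F1, with the aryl group cis to the acyloxy group to avoid the isopropyl group.
- Shi asymmetric epoxidation of the enol ester double bond follows, using the D-fructose-derived ketone catalyst (1,2:4,5-di-O-isopropylidene-β-D-erythro-2,3-hexodiulo-2,6-pyranose), KHSO5 and K2CO3 in MeCN–dimethoxymethane–water at 0 °C. The coumarin and senecioate alkenes are electron-poor and are left alone. The product is the enol ester epoxide F2, (2S,3R) as predicted by the spiro transition-state model.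
- The known stereospecific rearrangement of enol ester epoxides to α-acyloxy ketones (YbCl3 cat., CH2Cl2, rt, or gentle heating) shifts the acyloxy group from C2 to the benzylic carbon with inversion. This gives (S)-6 with the senecioyl group already in place.
- If the epoxide proves to have the opposite configuration, the strong-acid mode of the same rearrangement (cat. p-TsOH, retention at the benzylic carbon) or the enantiomeric ketone catalyst leads to the same (S)-6.

Step 2 (Meinwald rearrangement) is the second risk. Benzyl migration to the aldehyde, proton loss to the allylic alcohol, or participation of the ortho-methoxy group may compete with the hydride shift. The fallback avoids the epoxide; it sets out from 1 and comes back at 3.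
- Anti-Markovnikov hydroboration of the prenyl alkene (BH3·SMe2, THF, 0 °C) and oxidation with NaBO3·4H2O, which is mild enough for the lactone, give the secondary alcohol F3.
- Oxidation with Dess–Martin periodinane in CH2Cl2 then gives ketone 3.

Step 1 (epoxidation) is the third risk. The acid-labile trisubstituted epoxide can be opened by the 3-chlorobenzoic acid formed. The fallback builds the oxirane by the halohydrin route; it sets out from 1 and comes back at 2.
- N-bromosuccinimide in THF–water at 0 °C gives the Markovnikov bromohydrin F4 (hydroxyl at the tertiary carbon).
- K2CO3 in acetone closes it to the oxirane 2 by intramolecular Williamson displacement of bromide.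

Further compounds
F1 | step 3 | (Z)-1-(7-methoxy-2-oxo-2H-chromen-8-yl)-3-methylbut-1-en-2-yl 3-methylbut-2-enoate | COc1ccc2ccc(=O)oc2c1/C=C(\OC(=O)C=C(C)C)C(C)C
F2 | step 3 | (2S,3R)-3-(7-methoxy-2-oxo-2H-chromen-8-yl)-2-(propan-2-yl)oxiran-2-yl 3-methylbut-2-enoate | COc1ccc2ccc(=O)oc2c1[C@H]3O[C@]3(OC(=O)C=C(C)C)C(C)C
F3 | step 2 | (±)-8-(2-hydroxy-3-methylbutyl)-7-methoxy-2H-chromen-2-one | COc1ccc2ccc(=O)oc2c1CC(O)C(C)C
F4 | step 1 | (±)-8-(2-bromo-3-hydroxy-3-methylbutyl)-7-methoxy-2H-chromen-2-one | COc1ccc2ccc(=O)oc2c1CC(Br)C(C)(C)O
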